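**Strategy.** The 7‑hydroxyisoindolinone is taken apart at its benzene ring. The arene shares one C–C bond with the five‑membered lactam, whose other atoms are the orthoamide carbon, the imide nitrogen and the lactam carbonyl, and the phenol oxygen sits on the aryl carbon next to the one carrying the orthoamide carbon. A ruthenium‑catalysed [2+2+2] cycloaddition of acetylene with a diyne tethered through exactly these three atoms forms the benzene and the lactam in one operation and places boron, the phenol precursor, unambiguously. The precursor is the bicyclic orthoamide (a 1,3‑oxazinan‑4‑one bridged by the eleven‑membered ring) carrying a borylethynyl group on the orthoamide carbon and a propioloyl group on nitrogen.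

Key step: step 15

Remark (locants): C1–C12 are the carbons of the dodecanamide chain of 17 (C1 amide carbonyl, C3 and C10 carbinol carbons, C12 the CH2O carbon) and are kept for all fragments and later compounds; "orthoamide carbon" is the carbon bonded to N, O–C3 and O–C10.
Remark (assumption): the orthoamide epimer with the C10–O bond axial on the oxazinanone ring and the C‑substituent equatorial (S, as in the target) is taken to be the thermodynamically preferred one.
Remark (assumption): Pd(0) displaces the propargylic mesylates anti‑SN2′ and the allenylzinc adds syn‑SE2′, so each mesylate carbon is inverted overall.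
Remark (assumption): compounds 1, 4, 8, 10, 18, 21, 24 and 30 are taken as commercial.

**Step 1**
Reactants: 1 methyl (S)-3-hydroxy-2-methylpropanoate
Product: 2 methyl (S)-3-[(tert-butyldimethylsilyl)oxy]-2-methylpropanoate
Conditions: TBSCl, imidazole, CH2Cl2, 0 °C → rt
Reagents that add atoms: tert-butyldimethylsilyl chloride, CC(C)(C)[Si](C)(C)Cl
Why: Imidazole‑promoted silylation of the primary alcohol (silyl ether formation) is fast and leaves the α‑stereocentre untouched.

**Step 2**
Reactants: 2 methyl (S)-3-[(tert-butyldimethylsilyl)oxy]-2-methylpropanoate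
Product: 3 (S)-3-[(tert-butyldimethylsilyl)oxy]-2-methylpropanal
Conditions: DIBAL-H (1.05 equiv), CH2Cl2, −78 °C; Rochelle salt work-up; used crude
Reagents that add atoms: none
Why: DIBAL‑H half‑reduction of the ester stops at the tetrahedral aluminium hemiacetal at −78 °C and releases the aldehyde only on work‑up, so over‑reduction and α‑epimerisation should be avoided when the crude aldehyde is used at once.

**Step 3**
Reactants: 4 (S)-but-3-yn-2-ol
Product: 5 (S)-but-3-yn-2-yl methanesulfonate
Conditions: MsCl, Et3N, CH2Cl2, −78 → 0 °C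
Reagents that add atoms: methanesulfonyl chloride, CS(=O)(=O)Cl
Why: O‑Sulfonylation (mesylate formation) takes place at oxygen, so the carbinol configuration is retained.

**Step 4**
Reactants: 3 (S)-3-[(tert-butyldimethylsilyl)oxy]-2-methylpropanal; 5 (S)-but-3-yn-2-yl methanesulfonate
Product: 7 (2S,3R,4R)-1-[(tert-butyldimethylsilyl)oxy]-2,4-dimethylhex-5-yn-3-ol, via (M)-buta-1,2-dienyl(ethyl)zinc 6 (not isolated)
Conditions: Pd(OAc)2 (5 mol%), PPh3 (5 mol%), Et2Zn (3 equiv), THF, −78 → −20 °C
Reagents that add atoms: none
Why: Marshall propargylation: anti‑SN2′ palladation of 5, Pd→Zn exchange and syn‑SE2′ addition through a closed six‑membered transition state replace the C–O bond of 5 by the new C–C bond with net inversion (C9 becomes R) and place the C10 hydroxyl anti to the C9 methyl, the chiral reagent overriding the Felkin preference of 3 so that the anti,anti triad (C10 R) should result.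

**Step 5**
Reactants: 8 (R)-but-3-yn-2-ol
Product: 9 (R)-but-3-yn-2-yl methanesulfonate
Conditions: MsCl, Et3N, CH2Cl2, −78 → 0 °C
Reagents that add atoms: methanesulfonyl chloride, CS(=O)(=O)Cl
Why: O‑Sulfonylation (mesylate formation) with retention at the carbinol carbon.

**Step 6**
Reactants: 9 (R)-but-3-yn-2-yl methanesulfonate; 10 3-(benzyloxy)propanal
Product: 12 (3R,4S)-1-(benzyloxy)-4-methylhex-5-yn-3-ol, via (P)-buta-1,2-dienyl(ethyl)zinc 11 (not isolated)
Conditions: Pd(OAc)2 (5 mol%), PPh3 (5 mol%), Et2Zn (3 equiv), THF, −78 → −20 °C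
Reagents that add atoms: none
Why: The enantiomeric allenylzinc adds to the achiral aldehyde by the same Marshall anti‑SN2′/syn‑SE2′ sequence, setting C4 (S, net inversion of 9) and C3 (R, anti to the C4 methyl through the cyclic transition state) under pure reagent control.

**Step 7**
Reactants: 12 (3R,4S)-1-(benzyloxy)-4-methylhex-5-yn-3-ol
Product: 13 (3R,4S)-1-(benzyloxy)-6-bromo-4-methylhex-5-yn-3-ol
Conditions: NBS, AgNO3 (10 mol%), acetone, rt
Reagents that add atoms: N-bromosuccinimide, O=C1CCC(=O)N1Br
Why: Silver‑catalysed electrophilic bromination of the terminal alkyne (through the silver acetylide) gives the 1‑bromoalkyne without touching the carbinol or the benzyl ether.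

**Step 8**
Reactants: 7 (2S,3R,4R)-1-[(tert-butyldimethylsilyl)oxy]-2,4-dimethylhex-5-yn-3-ol; 13 (3R,4S)-1-(benzyloxy)-6-bromo-4-methylhex-5-yn-3-ol
Product: 14 (3R,4S,9R,10R,11S)-1-(benzyloxy)-12-[(tert-butyldimethylsilyl)oxy]-4,9,11-trimethyldodeca-5,7-diyne-3,10-diol
Conditions: CuCl (5 mol%), NH2OH·HCl, n-BuNH2, H2O/Et2O, 0 °C, slow addition of 13
Reagents that add atoms: none
Why: Cadiot–Chodkiewicz coupling of the copper(I) acetylide of 7 with bromoalkyne 13 gives the unsymmetrical 1,3‑diyne, hydroxylamine holding copper in the +1 state so that Glaser homocoupling should stay minor, and no stereocentre is involved.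

**Step 9**
Reactants: 14 (3R,4S,9R,10R,11S)-1-(benzyloxy)-12-[(tert-butyldimethylsilyl)oxy]-4,9,11-trimethyldodeca-5,7-diyne-3,10-diol
Product: 15 (3R,4S,9R,10R,11S)-12-[(tert-butyldimethylsilyl)oxy]-4,9,11-trimethyldodecane-1,3,10-triol
Conditions: H2 (1 atm), Pd(OH)2/C, EtOAc, rt
Reagents that add atoms: none
Why: Heterogeneous hydrogenation saturates the diyne to the (CH2)4 link and hydrogenolyses the benzyl ether in the same flask, while the silyl ether survives in ethyl acetate and the C4 and C9 stereocentres, which carry no activating group, should be retained.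

**Step 10**
Reactants: 15 (3R,4S,9R,10R,11S)-12-[(tert-butyldimethylsilyl)oxy]-4,9,11-trimethyldodecane-1,3,10-triol
Product: 16 (3R,4S,9R,10R,11S)-12-[(tert-butyldimethylsilyl)oxy]-3,10-dihydroxy-4,9,11-trimethyldodecanoic acid
Conditions: TEMPO (20 mol%), PhI(OAc)2 (2.4 equiv), MeCN/H2O, rt
Reagents that add atoms: water, O
Why: The TEMPO oxoammonium oxidation selects the primary alcohol and carries it through the aldehyde hydrate to the acid, leaving both secondary carbinols untouched.

**Step 11**
Reactants: 16 (3R,4S,9R,10R,11S)-12-[(tert-butyldimethylsilyl)oxy]-3,10-dihydroxy-4,9,11-trimethyldodecanoic acid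
Product: 17 (3R,4S,9R,10R,11S)-12-[(tert-butyldimethylsilyl)oxy]-3,10-dihydroxy-4,9,11-trimethyldodecanamide
Conditions: EDC·HCl, HOBt, NH4Cl, iPr2NEt, DMF, 0 °C → rt
Reagents that add atoms: ammonium chloride, [NH4+].[Cl-]
Why: Carbodiimide/HOBt amidation with ammonia liberated from NH4Cl acylates nitrogen much faster than the hindered secondary hydroxyls, giving the β‑hydroxy primary amide without elimination.

**Step 12**
Reactants: 17 (3R,4S,9R,10R,11S)-12-[(tert-butyldimethylsilyl)oxy]-3,10-dihydroxy-4,9,11-trimethyldodecanamide; 18 3,3,3-triethoxyprop-1-yne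
Product: 19 bicyclic C-ethynyl NH-orthoamide
Conditions: 18 (1.05 equiv), PPTS (10 mol%), PhMe (2 mM), 60 °C, 5 Å MS trap for EtOH; Et3N quench
Reagents that add atoms: none
Why: Acid‑catalysed orthoester exchange replaces the three ethoxy groups by the amide N–H, O–C3 (six‑membered 1,3‑oxazinan‑4‑one) and, at high dilution with ethanol removal, O–C10 (eleven‑membered ring); being reversible, it should funnel the orthoamide carbon to the S epimer in which the C10–O bond is axial (anomeric effect) and the ethynyl group and the C4 chain are equatorial.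

**Step 13**
Reactants: 19 bicyclic C-ethynyl NH-orthoamide
Product: 20 bicyclic C-(pinacolborylethynyl) NH-orthoamide
Conditions: LDA (2.1 equiv), THF, −78 °C; iPrOBpin (1.2 equiv); HCl·Et2O (2.1 equiv), −78 °C → rt; filtration under Ar, used crude
Reagents that add atoms: 2-isopropoxy-4,4,5,5-tetramethyl-1,3,2-dioxaborolane, CC(C)OB1OC(C)(C)C(C)(C)O1
Why: Two equivalents of LDA remove N–H and then C≡C–H, only the acetylide attacks the borate ester, and matched anhydrous HCl collapses the borate (classical lithiation–borylation of a terminal alkyne), while the lithium amidate holds the orthoamide closed and the medium never becomes acidic.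

**Step 14**
Reactants: 20 bicyclic C-(pinacolborylethynyl) NH-orthoamide; 21 propiolic acid
Product: 23 N-propioloyl C-(pinacolborylethynyl) bicyclic orthoamide, via propiolic anhydride 22 (not isolated)
Conditions: 21 (2.4 equiv), DCC (1.2 equiv), CH2Cl2, 0 °C, filtered; 20, LiHMDS (1.0 equiv), THF, −78 °C, then the anhydride solution, −78 °C
Reagents that add atoms: none
Why: N‑Acylation of the lithium amidate of 20 by the symmetric anhydride (imide formation) should be faster at −78 °C than conjugate addition to the ynoate, and the product, having no N–H, can no longer expel an alkoxy group, which locks the orthoamide configuration.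

**Step 15**
Reactants: 23 N-propioloyl C-(pinacolborylethynyl) bicyclic orthoamide; 24 acetylene
Product: 25 tetracyclic aryl pinacolboronate
Conditions: Cp*RuCl(cod) (10 mol%), HC≡CH (1 atm), DCE, rt, 23 added by syringe pump over 6 h
Reagents that add atoms: none
Why: Oxidative coupling of the two tethered alkynes on Cp*RuCl gives a ruthenacyclopentadiene in which the new bond between the inner alkyne carbons has already closed the five‑membered lactam as the ring fused to the metallacycle; insertion of acetylene into a Ru–C bond followed by C–C reductive elimination then closes the benzene ring and returns Ru(II). The closest known reactions are Cp*RuCl‑ and Rh(I)‑catalysed [2+2+2] cycloadditions of amide‑tethered 1,6‑diynes with monoalkynes to isoindolinones and of diynes with a pinacolboryl terminus to arylboronates. No stereocentre is formed, and the orthoamide carbon, none of whose bonds takes part, keeps the S configuration set in steps 12–14. Regiochemistry needs no control because acetylene is symmetrical, and the tether alone dictates that boron ends on the aryl carbon adjacent to the one bearing the orthoamide carbon. The selectivity that matters is cross‑ over homo‑cyclotrimerisation of 23: the three‑atom C–N–C(=O) tether with its quaternary orthoamide carbon should make the intramolecular coupling fast, the bulky boryl terminus makes 23 a poor monoalkyne partner, and a saturated acetylene solution with slow addition keeps the free diyne concentration low. The neutral, aprotic conditions should leave the alkynyl C–B bond, the imide and the orthoamide intact.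

**Step 16**
Reactants: 25 tetracyclic aryl pinacolboronate
Product: 26 tetracyclic phenol with silyloxymethyl side arm
Conditions: Me3NO (3 equiv), THF, rt → 45 °C; aqueous work-up
Reagents that add atoms: trimethylamine N-oxide, C[N+](C)(C)[O-]
Why: Amine‑oxide oxidation of the arylboronate (O→B coordination, 1,2‑aryl shift from boron to oxygen, hydrolysis of the aryl borate on work‑up) proceeds under neutral, non‑nucleophilic conditions that should spare the imide, the orthoamide and the silyl ether.

**Step 17**
Reactants: 26 tetracyclic phenol with silyloxymethyl side arm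
Product: 27 tetracyclic phenol primary alcohol
Conditions: TBAF, AcOH (1:1), THF, 0 °C → rt
Reagents that add atoms: none
Why: Fluoride cleaves the primary Si–O bond (desilylation), and acetic acid buffering keeps the medium from opening the imide.

**Step 18**
Reactants: 27 tetracyclic phenol primary alcohol
Product: 28 tetracyclic phenol aldehyde
Conditions: Dess–Martin periodinane, NaHCO3, CH2Cl2, 0 °C; used crude
Reagents that add atoms: none
Why: Dess–Martin oxidation under bicarbonate buffering gives the α‑branched aldehyde without enolisation, and the hydrogen‑bonded, electron‑poor phenol should not be oxidised at 0 °C.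

**Step 19**
Reactants: 28 tetracyclic phenol aldehyde
Product: 29 tetracyclic phenol carboxylic acid
Conditions: NaClO2, NaH2PO4, 2-methylbut-2-ene, t-BuOH/H2O, 0 °C
Reagents that add atoms: sodium chlorite, [Na+].[O-]Cl=O
Why: Pinnick oxidation converts the aldehyde to the acid through the chlorite adduct without enolising C11, the alkene scavenging HOCl before it can chlorinate the phenol.

**Step 20**
Reactants: 29 tetracyclic phenol carboxylic acid; 30 pyrrole
Product: 33 CNP0418824.1, via pyrrol-1-ylmagnesium bromide 31 (not isolated), via S-(pyridin-2-yl) thioester 32 (not isolated)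
Conditions: 2,2'-dipyridyl disulfide, PPh3, PhMe, rt; then 31 (5 equiv, from 30 and EtMgBr, THF, 0 °C), −78 °C; NH4Cl
Reagents that add atoms: none
Why: Mukaiyama redox condensation gives the 2‑pyridyl thioester, which the ambident pyrrolylmagnesium bromide acylates at C2 through a magnesium chelate (thioester‑to‑ketone acyl substitution), and the 2‑acylpyrrole, held as its N‑magnesio salt, should neither add a second equivalent nor enolise at C11.

**Compound list**

1 | methyl (S)-3-hydroxy-2-methylpropanoate | C[C@@H](CO)C(=O)OC | starting material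
2 | methyl (S)-3-[(tert-butyldimethylsilyl)oxy]-2-methylpropanoate | C[C@@H](CO[Si](C)(C)C(C)(C)C)C(=O)OC | intermediate
3 | (S)-3-[(tert-butyldimethylsilyl)oxy]-2-methylpropanal | C[C@@H](CO[Si](C)(C)C(C)(C)C)C=O | intermediate
4 | (S)-but-3-yn-2-ol | C[C@H](O)C#C | starting material
5 | (S)-but-3-yn-2-yl methanesulfonate | C[C@H](OS(C)(=O)=O)C#C | intermediate
6 | (M)-buta-1,2-dienyl(ethyl)zinc | CC[Zn]C([H])=[C@]=C([H])C | intermediate
7 | (2S,3R,4R)-1-[(tert-butyldimethylsilyl)oxy]-2,4-dimethylhex-5-yn-3-ol (C7–C12 fragment) | C[C@H](C#C)[C@@H](O)[C@@H](C)CO[Si](C)(C)C(C)(C)C | intermediate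
8 | (R)-but-3-yn-2-ol | C[C@@H](O)C#C | starting material
9 | (R)-but-3-yn-2-yl methanesulfonate | C[C@@H](OS(C)(=O)=O)C#C | intermediate
10 | 3-(benzyloxy)propanal | O=CCCOCc1ccccc1 | starting material
11 | (P)-buta-1,2-dienyl(ethyl)zinc | CC[Zn]C([H])=[C@@]=C([H])C | intermediate
12 | (3R,4S)-1-(benzyloxy)-4-methylhex-5-yn-3-ol (C1–C6 fragment) | C#C[C@H](C)[C@H](O)CCOCc1ccccc1 | intermediate
13 | (3R,4S)-1-(benzyloxy)-6-bromo-4-methylhex-5-yn-3-ol | BrC#C[C@H](C)[C@H](O)CCOCc1ccccc1 | intermediate
14 | (3R,4S,9R,10R,11S)-1-(benzyloxy)-12-[(tert-butyldimethylsilyl)oxy]-4,9,11-trimethyldodeca-5,7-diyne-3,10-diol | C[C@H](C#CC#C[C@H](C)[C@H](O)CCOCc1ccccc1)[C@@H](O)[C@@H](C)CO[Si](C)(C)C(C)(C)C | intermediate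
15 | (3R,4S,9R,10R,11S)-12-[(tert-butyldimethylsilyl)oxy]-4,9,11-trimethyldodecane-1,3,10-triol | C[C@H](CCCC[C@H](C)[C@H](O)CCO)[C@@H](O)[C@@H](C)CO[Si](C)(C)C(C)(C)C | intermediate
16 | (3R,4S,9R,10R,11S)-12-[(tert-butyldimethylsilyl)oxy]-3,10-dihydroxy-4,9,11-trimethyldodecanoic acid | C[C@H](CCCC[C@H](C)[C@H](O)CC(=O)O)[C@@H](O)[C@@H](C)CO[Si](C)(C)C(C)(C)C | intermediate
17 | (3R,4S,9R,10R,11S)-12-[(tert-butyldimethylsilyl)oxy]-3,10-dihydroxy-4,9,11-trimethyldodecanamide | C[C@H](CCCC[C@H](C)[C@H](O)CC(N)=O)[C@@H](O)[C@@H](C)CO[Si](C)(C)C(C)(C)C | intermediate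
18 | 3,3,3-triethoxyprop-1-yne | CCOC(OCC)(OCC)C#C | starting material
19 | bicyclic C-ethynyl NH-orthoamide: one carbon (S) bonded to the amide N, O–C3, O–C10 and ethynyl; six-membered 1,3-oxazinan-4-one (N, C1, C2, C3, O, orthoamide C) bridged by the eleven-membered ring (C3–C10, O, orthoamide C, O); 3R,4S,9R,10R,11S; C10 carries CH(CH3)CH2OTBS | C[C@@H]1CCCC[C@H](C)[C@H]2CC(=O)N[C@](C#C)(O[C@H]1[C@@H](C)CO[Si](C)(C)C(C)(C)C)O2 | intermediate
20 | bicyclic C-(pinacolborylethynyl) NH-orthoamide: as 19 with C≡C–Bpin on the orthoamide carbon | C[C@@H]1CCCC[C@H](C)[C@H]2CC(=O)N[C@](C#CB3OC(C)(C)C(C)(C)O3)(O[C@H]1[C@@H](C)CO[Si](C)(C)C(C)(C)C)O2 | intermediate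
21 | propiolic acid | C#CC(=O)O | starting material
22 | propiolic anhydride | C#CC(=O)OC(=O)C#C | intermediate
23 | N-propioloyl C-(pinacolborylethynyl) bicyclic orthoamide: as 20 with N–C(=O)C≡CH (key-step precursor) | C[C@@H]1CCCC[C@H](C)[C@H]2CC(=O)N(C(=O)C#C)[C@](C#CB3OC(C)(C)C(C)(C)O3)(O[C@H]1[C@@H](C)CO[Si](C)(C)C(C)(C)C)O2 | intermediate
24 | acetylene | C#C | starting material
25 | tetracyclic aryl pinacolboronate: isoindolin-1-one fused through N and the orthoamide carbon (S) to the bicycle of 19, Bpin on the aryl carbon next to the one bearing the orthoamide carbon; side arm CH(CH3)CH2OTBS; 3R,4S,9R,10R,11S | C[C@@H]1CCCC[C@H](C)[C@H]2CC(=O)N3C(=O)c4cccc(B5OC(C)(C)C(C)(C)O5)c4[C@@]3(O[C@H]1[C@@H](C)CO[Si](C)(C)C(C)(C)C)O2 | intermediate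
26 | tetracyclic phenol with silyloxymethyl side arm: as 25 with OH in place of Bpin | C[C@@H]1CCCC[C@H](C)[C@H]2CC(=O)N3C(=O)c4cccc(O)c4[C@@]3(O[C@H]1[C@@H](C)CO[Si](C)(C)C(C)(C)C)O2 | intermediate
27 | tetracyclic phenol primary alcohol: side arm CH(CH3)CH2OH (C11 S) | C[C@@H]1CCCC[C@H](C)[C@H]2CC(=O)N3C(=O)c4cccc(O)c4[C@@]3(O[C@H]1[C@@H](C)CO)O2 | intermediate
28 | tetracyclic phenol aldehyde: side arm CH(CH3)CHO (C11 R by priority change) | C[C@@H]1CCCC[C@H](C)[C@H]2CC(=O)N3C(=O)c4cccc(O)c4[C@@]3(O[C@H]1[C@@H](C)C=O)O2 | intermediate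
29 | tetracyclic phenol carboxylic acid: side arm CH(CH3)CO2H (C11 R) | C[C@@H]1CCCC[C@H](C)[C@H]2CC(=O)N3C(=O)c4cccc(O)c4[C@@]3(O[C@H]1[C@@H](C)C(=O)O)O2 | intermediate
30 | pyrrole | c1cc[nH]c1 | starting material
31 | pyrrol-1-ylmagnesium bromide | Br[Mg]n1cccc1 | intermediate
32 | S-(pyridin-2-yl) thioester of 29: side arm CH(CH3)C(=O)S(2-pyridyl) (C11 R) | C[C@@H]1CCCC[C@H](C)[C@H]2CC(=O)N3C(=O)c4cccc(O)c4[C@@]3(O[C@H]1[C@@H](C)C(=O)Sc1ccccn1)O2 | intermediate
33 | CNP0418824.1: side arm CH(CH3)C(=O)(1H-pyrrol-2-yl); 3R,4S,9R,10R,11R, orthoamide carbon S | C[C@@H]1CCCC[C@H](C)[C@H]2CC(=O)N3C(=O)c4cccc(O)c4[C@@]3(O[C@H]1[C@@H](C)C(=O)c1ccc[nH]1)O2 | target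

**Total step count:** 20.
**Longest linear sequence:** 16 steps (1, 2, 4, 8–20, from compound 1).

**Steps most likely to fail**

1. Step 12. What may go wrong: once the six‑membered ring has formed, loss of the third ethanol by elimination toward the conjugated cyclic N‑acyl imidate can compete with closure of the strained, entropically costly eleven‑membered ring, oligomeric orthoesters can form, and the orthoamide carbon can settle in the other epimer. Fallback: setting out from 17, condensation with 18 (PPTS, PhMe, 80 °C, 0.1 M) is run deliberately to the monocyclic imidate, the 2‑ethynyl‑5,6‑dihydro‑4H‑1,3‑oxazin‑4‑one with free C10 hydroxyl F1. The large ring is then closed under anionic, kinetic conditions: LDA (2.1 equiv, THF, −78 °C) turns the C10 alkoxide onto the C=N carbon, where the charge passes from an alkoxide to the better‑stabilised amidate, and the second equivalent metalates the alkyne. iPrOBpin followed by matched HCl·Et2O should then give 20, where the route is rejoined; 20 is N‑acylated without delay.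

2. Step 15. What may go wrong: self‑oligomerisation of 23 through its own alkynes can outrun capture of the metallacycle by dissolved acetylene, oxidative coupling at the hindered boryl alkyne can be slow, and the alkynyl C–B bond can be lost by protodeboronation. Fallback: setting out from 23, the gas is replaced by a liquid alkene partner in a formal cyclotrimerisation. With [Rh(cod)2]BF4/rac‑BINAP and vinyl acetate as co‑solvent (CH2Cl2, rt), the diyne and the enol ester should give the cyclohexadienyl acetate F2 (one regioisomer shown; both converge), which aromatises by loss of acetic acid to 25.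

3. Step 14. What may go wrong: conjugate addition of the amidate or of released propiolate to the activated alkyne, O‑acylation without rearrangement to nitrogen, or opening of the amidate before it is trapped. Fallback: setting out from 19, nitrogen is acylated first with 3‑(trimethylsilyl)propioloyl chloride (LiHMDS, THF, −78 °C) to the N‑(3‑trimethylsilylpropioloyl) C‑ethynyl orthoamide F3. With no N–H left, one equivalent of LiHMDS, iPrOBpin and HCl·Et2O should give the silyl‑capped boryl diyne F4. Cyclotrimerisation with acetylene as in step 15 gives the arylboronate with SiMe3 ortho to the lactam carbonyl F5, and Me3NO gives the silylated phenol F6. Excess TBAF in THF then removes the TBS ether and, by fluoride‑induced ipso‑protodesilylation assisted by the ortho carbonyl, the aryl silyl group, rejoining the route at 27.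

**Further compounds**

F1 | step 12 | 2-ethynyl-5,6-dihydro-4H-1,3-oxazin-4-one carrying the C4–C12 chain at ring C6, C10 hydroxyl free | C[C@H](CCCC[C@H](C)[C@H]1CC(=O)N=C(C#C)O1)[C@@H](O)[C@@H](C)CO[Si](C)(C)C(C)(C)C
F2 | step 15 | cyclohexadienyl acetate (dihydro form of 25 with OAc on one sp3 ring carbon) | C[C@@H]1CCCC[C@H](C)[C@H]2CC(=O)N3C(=O)C4=CCC(OC(C)=O)C(B5OC(C)(C)C(C)(C)O5)=C4[C@@]3(O[C@H]1[C@@H](C)CO[Si](C)(C)C(C)(C)C)O2
F3 | step 14 | N-(3-trimethylsilylpropioloyl) C-ethynyl bicyclic orthoamide | C[C@@H]1CCCC[C@H](C)[C@H]2CC(=O)N(C(=O)C#C[Si](C)(C)C)[C@](C#C)(O[C@H]1[C@@H](C)CO[Si](C)(C)C(C)(C)C)O2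
F4 | step 14 | N-(3-trimethylsilylpropioloyl) C-(pinacolborylethynyl) bicyclic orthoamide | C[C@@H]1CCCC[C@H](C)[C@H]2CC(=O)N(C(=O)C#C[Si](C)(C)C)[C@](C#CB3OC(C)(C)C(C)(C)O3)(O[C@H]1[C@@H](C)CO[Si](C)(C)C(C)(C)C)O2
F5 | step 14 | tetracyclic aryl pinacolboronate with SiMe3 ortho to the lactam carbonyl | C[C@@H]1CCCC[C@H](C)[C@H]2CC(=O)N3C(=O)c4c([Si](C)(C)C)ccc(B5OC(C)(C)C(C)(C)O5)c4[C@@]3(O[C@H]1[C@@H](C)CO[Si](C)(C)C(C)(C)C)O2
F6 | step 14 | tetracyclic phenol with SiMe3 ortho to the lactam carbonyl | C[C@@H]1CCCC[C@H](C)[C@H]2CC(=O)N3C(=O)c4c([Si](C)(C)C)ccc(O)c4[C@@]3(O[C@H]1[C@@H](C)CO[Si](C)(C)C(C)(C)C)O2
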